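**Plan**

1. Locants used in the text: C4 = gem-dimethyl carbon, C5 = ring-fusion CH, C10 = methyl-bearing ring-fusion carbon, C8=C9 = ring alkene, C11 to C15 = chain carbons counted from C9, C16 = butenolide carbon that carries the chain (compound names use naphthalene locants).
2. Retrosynthetic cuts: C15=C16 (vinylogous aldol addition and elimination), C12–C13 (B-alkyl Suzuki–Miyaura coupling), C11=C12 (Wittig, C12 enters as a vinyl CH2), then ring B at C5–C6 and C9–C10 in one [4+2] annulation.
3. Enabling feature: ring B is a cyclohexene whose two bonds to ring A end on the adjacent pair C5(H)/C10(CH3), and C5 is flanked by C4. With C4 held at the ketone level this pair is the α,β-unit of 3-methylcyclohex-2-en-1-one, while C6–C7–C8(O)=C9–C11 is a 3-silyloxypenta-2,4-dienoate whose oxygen later becomes the C8 methyl group and whose ester becomes C11.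
4. Forward order: ring A is bought, ring B is closed in step 3, C8–O is exchanged for CH3 through the enol triflate, the C4 ketone is turned into the gem-dimethyl group, the ester is taken to a vinyl group, the chain C13–C15 is coupled on and the butenolide is attached last.
5. Stereochemistry: C10 from the chiral Lewis acid in step 3; C5 from base equilibration next to the C4 ketone to the trans-decalin (step 5); the C13=C14 (E) alkene from anti-hydroalumination/iodination and stereoretentive coupling; the C15=C16 (Z) alkene from the elimination in step 14.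

Key step: step 3

Remark: the sense of induction of the chiral Lewis acid in step 3 is assigned by analogy with cycloadditions of 2-cycloalkenones; should it prove opposite, the enantiomeric catalyst from (R)-diphenylprolinol would be used in the same step. β-Keto esters are drawn in the keto form.

Step 1
Reactants: 1 methyl 5-methoxy-3-oxopentanoate
Product: 2 methyl 3-oxopent-4-enoate
Conditions: TsOH·H2O (catalytic), hydroquinone (trace), neat, 110 °C, reduced pressure, product distilled out and used at once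
Reagents that add atoms: none
Why: Acid-catalysed β-elimination of methanol from the β-methoxy ketone through its enol should give the vinyl ketone, which is removed from the acid by distillation as it forms, and no stereocentre is created.

Step 2
Reactants: 2 methyl 3-oxopent-4-enoate
Product: 3 methyl (2Z)-3-[(tert-butyldimethylsilyl)oxy]penta-2,4-dienoate
Conditions: TBSOTf, Et3N, CH2Cl2, 0 °C
Reagents that add atoms: tert-butyldimethylsilyl trifluoromethanesulfonate, CC(C)(C)[Si](C)(C)OS(=O)(=O)C(F)(F)F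
Why: Silyl enol ether formation from the enolised β-keto ester (soft enolisation by the amine, O-silylation by the silyl triflate) should give the 2-silyloxy diene with the (Z)-enol ether geometry that places the ester on the outside of the s-cis diene.

Step 3
Reactants: 3 methyl (2Z)-3-[(tert-butyldimethylsilyl)oxy]penta-2,4-dienoate; 4 3-methylcyclohex-2-en-1-one
Product: 6 methyl (1S,4aS,8aS)-8a-methyl-2,5-dioxodecahydronaphthalene-1-carboxylate (cis-fused), via silyl enol ether cycloadduct 5 (not isolated)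
Conditions: (S)-3,3-diphenyl-1-(o-tolyl)tetrahydro-1H,3H-pyrrolo[1,2-c][1,3,2]oxazaborole·AlBr3 (10 mol %), CH2Cl2, −78 to −20 °C; then 1 M HCl, THF, 0 °C
Reagents that add atoms: none
Why: Proposed new method: the AlBr3-activated oxazaborolidine binds the carbonyl of 4, the ester-bearing diene terminus of 3 (the nucleophilic carbon of the silyl enol ether) adds to the methyl-bearing β-carbon (Mukaiyama–Michael addition) and the enolate so formed closes onto the silyl-activated vinyl ketone terminus (second Michael addition), a stepwise formal Diels–Alder [4+2] annulation that makes the C9–C10 and C5–C6 bonds. The closest known reaction types are the Diels–Alder reaction of hindered 2-silyloxydienes with β,β-disubstituted cycloalkenones promoted by AlBr3/AlMe3 (racemic) and the enantioselective Diels–Alder reaction of 2-cycloalkenones catalysed by AlBr3-activated oxazaborolidines, which has not been shown for a β-methyl enone. Ring B (six-membered) is closed by intermolecular [4+2] addition across the enone C=C, its second bond by a 6-(enolexo)-endo-trig Michael closure. The quaternary centre C10 is set by the catalyst, which should shield one face of the coordinated enone (the catalyst hand is chosen for 8aS); C5 is formed cis by suprafacial addition and is corrected in step 5, and the endo centre C9 is erased in step 4. The step needs regioselectivity (ester-bearing terminus to the β-carbon), secured by the 3-silyloxy donor of 3 and the polarisation of the enone, and 1,4- rather than 1,2-addition, secured by the soft silyl enol ether nucleophile and the hindered ketone.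

Step 4
Reactants: 6 methyl (1S,4aS,8aS)-8a-methyl-2,5-dioxodecahydronaphthalene-1-carboxylate
Product: 7 methyl (4aS,8aS)-8a-methyl-5-oxo-2-{[(trifluoromethyl)sulfonyl]oxy}-3,4,4a,5,6,7,8,8a-octahydronaphthalene-1-carboxylate (cis-fused)
Conditions: Tf2O, iPr2NEt, CH2Cl2, −78 °C
Reagents that add atoms: trifluoromethanesulfonic anhydride, O=S(=O)(OS(=O)(=O)C(F)(F)F)C(F)(F)F
Why: Enol triflate formation by O-sulfonylation of the β-keto ester, whose enol is far more acidic than the ring-A ketone, should fix the ring-B double bond between C8 and C9 and remove the C9 stereocentre.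

Step 5
Reactants: 7 methyl (4aS,8aS)-8a-methyl-5-oxo-2-{[(trifluoromethyl)sulfonyl]oxy}-3,4,4a,5,6,7,8,8a-octahydronaphthalene-1-carboxylate
Product: 9 methyl (4aR,8aS)-2,8a-dimethyl-5-oxo-3,4,4a,5,6,7,8,8a-octahydronaphthalene-1-carboxylate (trans-fused), via cis-fused keto ester 8 (not isolated)
Conditions: MeZnCl, Pd(PPh3)4 (5 mol %), THF, 50 °C; then NaOMe (0.2 equiv), MeOH, rt
Reagents that add atoms: methylzinc chloride, C[Zn]Cl
Why: Negishi cross-coupling should replace the triflate by methyl without moving the alkene, and methoxide then equilibrates the ring-fusion CH next to the ketone to the more stable trans-decalin (as in 4-oxo-5α-steroids, where the carbonyl carbon removes one syn-axial contact of the angular methyl), which sets C5; no retro-Michael path exists once C9 is sp2.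

Step 6
Reactants: 9 methyl (4aR,8aS)-2,8a-dimethyl-5-oxo-3,4,4a,5,6,7,8,8a-octahydronaphthalene-1-carboxylate
Product: 10 methyl (4aS,8aS)-2,5,5,8a-tetramethyl-3,4,4a,5,6,7,8,8a-octahydronaphthalene-1-carboxylate
Conditions: Me2Zn, TiCl4, CH2Cl2, −30 °C to rt
Reagents that add atoms: dimethylzinc, C[Zn]C (both methyl groups, delivered through Me2TiCl2 formed with TiCl4)
Why: Direct geminal dimethylation of the ketone with Me2TiCl2 (methyl addition, ionisation of the titanium alkoxide, second methyl transfer) should convert the activating carbonyl into the gem-dimethyl carbon while the ester and the electron-poor tetrasubstituted alkene are not attacked and no stereocentre is touched.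

Step 7
Reactants: 10 methyl (4aS,8aS)-2,5,5,8a-tetramethyl-3,4,4a,5,6,7,8,8a-octahydronaphthalene-1-carboxylate
Product: 11 [(4aS,8aS)-2,5,5,8a-tetramethyl-3,4,4a,5,6,7,8,8a-octahydronaphthalen-1-yl]methanol
Conditions: iBu2AlH, CH2Cl2, −78 to 0 °C
Reagents that add atoms: none
Why: 1,2-Hydride reduction of the conjugated ester by iBu2AlH should give the allylic alcohol without touching the tetrasubstituted alkene, and no stereocentre is formed.

Step 8
Reactants: 11 [(4aS,8aS)-2,5,5,8a-tetramethyl-3,4,4a,5,6,7,8,8a-octahydronaphthalen-1-yl]methanol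
Product: 12 (4aS,8aS)-2,5,5,8a-tetramethyl-3,4,4a,5,6,7,8,8a-octahydronaphthalene-1-carbaldehyde
Conditions: MnO2, CH2Cl2, rt
Reagents that add atoms: none
Why: Allylic oxidation with MnO2 should stop cleanly at the conjugated, non-enolisable aldehyde.

Step 9
Reactants: 12 (4aS,8aS)-2,5,5,8a-tetramethyl-3,4,4a,5,6,7,8,8a-octahydronaphthalene-1-carbaldehyde
Product: 13 (4aS,8aS)-1-ethenyl-2,5,5,8a-tetramethyl-3,4,4a,5,6,7,8,8a-octahydronaphthalene
Conditions: Ph3PCH3Br, KOtBu, THF, 0 °C to rt
Reagents that add atoms: methyltriphenylphosphonium bromide, C[P+](c1ccccc1)(c1ccccc1)c1ccccc1.[Br-]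
Why: Wittig methylenation with the small unstabilised ylide should convert the hindered aldehyde into the terminal vinyl group that supplies C12.

Step 10
Reactants: 14 but-2-yne-1,4-diol
Product: 15 4-[(tert-butyldimethylsilyl)oxy]but-2-yn-1-ol
Conditions: TBSCl, imidazole, DMF, 0 °C (diol in excess)
Reagents that add atoms: tert-butyldimethylsilyl chloride, CC(C)(C)[Si](C)(C)Cl
Why: Silyl ether formation on the symmetrical diol used in excess should give the mono-ether, and the unreacted diol is washed out with water.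

Step 11
Reactants: 15 4-[(tert-butyldimethylsilyl)oxy]but-2-yn-1-ol
Product: 17 (2Z)-4-[(tert-butyldimethylsilyl)oxy]-3-iodobut-2-en-1-ol, via cyclic alkenylalanate 16 (not isolated)
Conditions: NaAlH2(OCH2CH2OCH3)2, THF, 0 °C; then I2, THF, −78 to 0 °C
Reagents that add atoms: iodine, II
Why: Hydroxyl-directed anti-hydroalumination of the propargylic alcohol should place hydride on C2 and aluminium on C3 in a five-membered alanate, and iodinolysis with retention gives the (Z)-vinyl iodide that fixes the later C13=C14 geometry, the low temperature suppressing β-elimination of the silyloxy group to an allene.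

Step 12
Reactants: 13 (4aS,8aS)-1-ethenyl-2,5,5,8a-tetramethyl-3,4,4a,5,6,7,8,8a-octahydronaphthalene; 17 (2Z)-4-[(tert-butyldimethylsilyl)oxy]-3-iodobut-2-en-1-ol
Product: 19 (2E)-3-({[tert-butyl(dimethyl)silyl]oxy}methyl)-5-[(4aS,8aS)-2,5,5,8a-tetramethyl-3,4,4a,5,6,7,8,8a-octahydronaphthalen-1-yl]pent-2-en-1-ol, via B-alkyl borane 18 (not isolated)
Conditions: 9-BBN-H, THF, 0 °C to rt; then 17, PdCl2(dppf) (5 mol %), AsPh3, Cs2CO3, DMF/H2O, rt
Reagents that add atoms: none
Why: 9-BBN-H should hydroborate only the monosubstituted vinyl group at its terminus (the tetrasubstituted alkene is inert), and B-alkyl Suzuki–Miyaura coupling with the vinyl iodide proceeds with retention of the alkene geometry to join C12 to C13.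

Step 13
Reactants: 19 (2E)-3-({[tert-butyl(dimethyl)silyl]oxy}methyl)-5-[(4aS,8aS)-2,5,5,8a-tetramethyl-3,4,4a,5,6,7,8,8a-octahydronaphthalen-1-yl]pent-2-en-1-ol
Product: 20 (2E)-3-({[tert-butyl(dimethyl)silyl]oxy}methyl)-5-[(4aS,8aS)-2,5,5,8a-tetramethyl-3,4,4a,5,6,7,8,8a-octahydronaphthalen-1-yl]pent-2-enal
Conditions: MnO2, CH2Cl2, rt
Reagents that add atoms: none
Why: Allylic oxidation with MnO2 should give the enal under neutral conditions that leave the silyl ether, the ring alkene and the alkene geometry untouched.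

Step 14
Reactants: 20 (2E)-3-({[tert-butyl(dimethyl)silyl]oxy}methyl)-5-[(4aS,8aS)-2,5,5,8a-tetramethyl-3,4,4a,5,6,7,8,8a-octahydronaphthalen-1-yl]pent-2-enal; 21 4-methylfuran-2(5H)-one
Product: 24 (5Z)-5-{(2E)-3-({[tert-butyl(dimethyl)silyl]oxy}methyl)-5-[(4aS,8aS)-2,5,5,8a-tetramethyl-3,4,4a,5,6,7,8,8a-octahydronaphthalen-1-yl]pent-2-en-1-ylidene}-4-methylfuran-2(5H)-one, via 2-silyloxyfuran 22 (not isolated), via silylated aldol adduct 23 (not isolated)
Conditions: 21, TBSOTf, iPr2NEt, CH2Cl2, 0 °C; then 20, −78 °C; then DBU, −78 °C to rt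
Reagents that add atoms: none
Why: In situ silyloxyfuran formation, vinylogous Mukaiyama aldol addition through the furan C5 to the silyl-activated aldehyde (1,2-addition) and DBU-induced E1cB loss of silanol should give the γ-alkylidene butenolide, the (Z)-isomer being favoured because it keeps the chain away from the C4 methyl group of the lactone ring.

Step 15
Reactants: 24 (5Z)-5-{(2E)-3-({[tert-butyl(dimethyl)silyl]oxy}methyl)-5-[(4aS,8aS)-2,5,5,8a-tetramethyl-3,4,4a,5,6,7,8,8a-octahydronaphthalen-1-yl]pent-2-en-1-ylidene}-4-methylfuran-2(5H)-one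
Product: 25 (5Z)-5-{(2E)-3-(hydroxymethyl)-5-[(4aS,8aS)-2,5,5,8a-tetramethyl-3,4,4a,5,6,7,8,8a-octahydronaphthalen-1-yl]pent-2-en-1-ylidene}-4-methylfuran-2(5H)-one
Conditions: HF·pyridine, pyridine, THF, 0 °C
Reagents that add atoms: none
Why: Desilylation of the primary silyl ether by buffered fluoride under non-basic conditions should leave the base-sensitive trienyl lactone and both alkene geometries intact.

**Compound list**

1 | methyl 5-methoxy-3-oxopentanoate | COCCC(=O)CC(=O)OC | starting material
2 | methyl 3-oxopent-4-enoate | C=CC(=O)CC(=O)OC | intermediate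
3 | methyl (2Z)-3-[(tert-butyldimethylsilyl)oxy]penta-2,4-dienoate | COC(=O)/C=C(\O[Si](C)(C)C(C)(C)C)C=C | intermediate
4 | 3-methylcyclohex-2-en-1-one | CC1=CC(=O)CCC1 | starting material
5 | methyl (1S,4aS,8aS)-2-[(tert-butyldimethylsilyl)oxy]-8a-methyl-5-oxo-1,4,4a,5,6,7,8,8a-octahydronaphthalene-1-carboxylate (cis-fused, not isolated) | COC(=O)[C@@H]1C(O[Si](C)(C)C(C)(C)C)=CC[C@@H]2C(=O)CCC[C@]12C | intermediate
6 | methyl (1S,4aS,8aS)-8a-methyl-2,5-dioxodecahydronaphthalene-1-carboxylate (cis-fused; C1 equilibrates through the enol) | COC(=O)[C@@H]1C(=O)CC[C@@H]2C(=O)CCC[C@]12C | intermediate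
7 | methyl (4aS,8aS)-8a-methyl-5-oxo-2-{[(trifluoromethyl)sulfonyl]oxy}-3,4,4a,5,6,7,8,8a-octahydronaphthalene-1-carboxylate (cis-fused) | COC(=O)C1=C(OS(=O)(=O)C(F)(F)F)CC[C@@H]2C(=O)CCC[C@]12C | intermediate
8 | methyl (4aS,8aS)-2,8a-dimethyl-5-oxo-3,4,4a,5,6,7,8,8a-octahydronaphthalene-1-carboxylate (cis-fused, not isolated) | COC(=O)C1=C(C)CC[C@@H]2C(=O)CCC[C@]12C | intermediate
9 | methyl (4aR,8aS)-2,8a-dimethyl-5-oxo-3,4,4a,5,6,7,8,8a-octahydronaphthalene-1-carboxylate (trans-fused) | COC(=O)C1=C(C)CC[C@H]2C(=O)CCC[C@]12C | intermediate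
10 | methyl (4aS,8aS)-2,5,5,8a-tetramethyl-3,4,4a,5,6,7,8,8a-octahydronaphthalene-1-carboxylate | COC(=O)C1=C(C)CC[C@H]2C(C)(C)CCC[C@]12C | intermediate
11 | [(4aS,8aS)-2,5,5,8a-tetramethyl-3,4,4a,5,6,7,8,8a-octahydronaphthalen-1-yl]methanol | OCC1=C(C)CC[C@H]2C(C)(C)CCC[C@]12C | intermediate
12 | (4aS,8aS)-2,5,5,8a-tetramethyl-3,4,4a,5,6,7,8,8a-octahydronaphthalene-1-carbaldehyde | O=CC1=C(C)CC[C@H]2C(C)(C)CCC[C@]12C | intermediate
13 | (4aS,8aS)-1-ethenyl-2,5,5,8a-tetramethyl-3,4,4a,5,6,7,8,8a-octahydronaphthalene | C=CC1=C(C)CC[C@H]2C(C)(C)CCC[C@]12C | intermediate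
14 | but-2-yne-1,4-diol | OCC#CCO | starting material
15 | 4-[(tert-butyldimethylsilyl)oxy]but-2-yn-1-ol | OCC#CCO[Si](C)(C)C(C)(C)C | intermediate
16 | sodium 3-({[tert-butyl(dimethyl)silyl]oxy}methyl)-2,2-bis(2-methoxyethoxy)-2,5-dihydro-1,2-oxaaluminol-2-uide (cyclic alkenylalanate, not isolated) | [Na+].CC(C)(C)[Si](C)(C)OCC1=CCO[Al-]1(OCCOC)OCCOC | intermediate
17 | (2Z)-4-[(tert-butyldimethylsilyl)oxy]-3-iodobut-2-en-1-ol | OC/C=C(\I)CO[Si](C)(C)C(C)(C)C | intermediate
18 | 9-{2-[(4aS,8aS)-2,5,5,8a-tetramethyl-3,4,4a,5,6,7,8,8a-octahydronaphthalen-1-yl]ethyl}-9-borabicyclo[3.3.1]nonane (not isolated) | B1(CCC2=C(C)CC[C@H]3C(C)(C)CCC[C@]23C)C2CCCC1CCC2 | intermediate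
19 | (2E)-3-({[tert-butyl(dimethyl)silyl]oxy}methyl)-5-[(4aS,8aS)-2,5,5,8a-tetramethyl-3,4,4a,5,6,7,8,8a-octahydronaphthalen-1-yl]pent-2-en-1-ol | OC/C=C(/CO[Si](C)(C)C(C)(C)C)CCC1=C(C)CC[C@H]2C(C)(C)CCC[C@]12C | intermediate
20 | (2E)-3-({[tert-butyl(dimethyl)silyl]oxy}methyl)-5-[(4aS,8aS)-2,5,5,8a-tetramethyl-3,4,4a,5,6,7,8,8a-octahydronaphthalen-1-yl]pent-2-enal | O=C/C=C(/CO[Si](C)(C)C(C)(C)C)CCC1=C(C)CC[C@H]2C(C)(C)CCC[C@]12C | intermediate
21 | 4-methylfuran-2(5H)-one | CC1=CC(=O)OC1 | starting material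
22 | tert-butyl(dimethyl)[(4-methylfuran-2-yl)oxy]silane (not isolated) | Cc1coc(O[Si](C)(C)C(C)(C)C)c1 | intermediate
23 | 5-[(2E)-1-{[tert-butyl(dimethyl)silyl]oxy}-3-({[tert-butyl(dimethyl)silyl]oxy}methyl)-5-[(4aS,8aS)-2,5,5,8a-tetramethyl-3,4,4a,5,6,7,8,8a-octahydronaphthalen-1-yl]pent-2-en-1-yl]-4-methylfuran-2(5H)-one (both new centres unassigned, not isolated) | CC1=CC(=O)OC1C(O[Si](C)(C)C(C)(C)C)/C=C(/CO[Si](C)(C)C(C)(C)C)CCC1=C(C)CC[C@H]2C(C)(C)CCC[C@]12C | intermediate
24 | (5Z)-5-{(2E)-3-({[tert-butyl(dimethyl)silyl]oxy}methyl)-5-[(4aS,8aS)-2,5,5,8a-tetramethyl-3,4,4a,5,6,7,8,8a-octahydronaphthalen-1-yl]pent-2-en-1-ylidene}-4-methylfuran-2(5H)-one | CC1=CC(=O)O/C1=C\C=C(\CO[Si](C)(C)C(C)(C)C)CCC1=C(C)CC[C@H]2C(C)(C)CCC[C@]12C | intermediate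
25 | (5Z)-5-{(2E)-3-(hydroxymethyl)-5-[(4aS,8aS)-2,5,5,8a-tetramethyl-3,4,4a,5,6,7,8,8a-octahydronaphthalen-1-yl]pent-2-en-1-ylidene}-4-methylfuran-2(5H)-one | CC1=CC(=O)O/C1=C\C=C(\CO)CCC1=C(C)CC[C@H]2C(C)(C)CCC[C@]12C | target

**Step count and risks**

Total step count: 15. Longest linear sequence: 13 steps (steps 1 to 9 and 12 to 15).

Steps most likely to fail:

Step 3 (bears the label "Proposed new method:"). The β,β-disubstituted enone may add too slowly to the ester-deactivated diene under the chiral catalyst, so that desilylation and polymerisation of the diene take over, or the facial selectivity may be poor. The fallback uses known chemistry and sets out from 3 and 4. The annulation is run without asymmetric induction with the mixed Lewis acid AlBr3/AlMe3 (toluene/CH2Cl2, −5 °C), conditions established for hindered 2-silyloxydienes and β,β-disubstituted cycloalkenones, and should give the racemic silyl enol ether cycloadduct F1. Hydrolysis (1 M HCl, THF) gives the racemic cis-fused diketo ester F2, Tf2O/iPr2NEt the racemic enol triflate F3, Negishi methylation (MeZnCl, Pd(PPh3)4) the racemic cis-fused keto ester F4, and NaOMe/MeOH the racemic trans-fused keto ester F5. The enantiomers of F5 are separated by preparative chromatography on a chiral stationary phase (cellulose tris(3,5-dimethylphenylcarbamate)); the (4aR,8aS) enantiomer is 9, where the route is rejoined.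

Step 6. Ionisation at C4 next to the ring-fusion CH may be followed by elimination or Wagner–Meerwein shifts instead of delivery of the second methyl group. The fallback sets out from 9. Wittig methylenation (Ph3PCH3Br, KOtBu, THF) should give the exocyclic alkene methyl (4aS,8aS)-2,8a-dimethyl-5-methylidene-3,4,4a,5,6,7,8,8a-octahydronaphthalene-1-carboxylate F6. Simmons–Smith cyclopropanation (Et2Zn, CH2I2, CH2Cl2) of this only electron-rich alkene gives the spirocyclopropane F7. Hydrogenolysis (H2, PtO2, AcOH) opens the distal CH2–CH2 bond of the cyclopropane to the gem-dimethyl group and returns to the route at 10.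

Step 14. Competitive soft enolisation of the enal to a silyl dienol ether, incomplete elimination, or scrambling of alkene geometry under DBU may erode the one-pot aldol–elimination. The fallback sets out from 20. Colvin homologation (Me3SiCHN2, LiN(iPr)2, THF, −78 °C to rt) should give the enyne tert-butyl(dimethyl){[(2E)-2-{2-[(4aS,8aS)-2,5,5,8a-tetramethyl-3,4,4a,5,6,7,8,8a-octahydronaphthalen-1-yl]ethyl}pent-2-en-4-yn-1-yl]oxy}silane F8. Tandem Sonogashira coupling and 5-exo-dig lactonisation with (2Z)-3-iodobut-2-enoic acid (Pd(PPh3)4, CuI, Et3N, MeCN, rt) then builds the (Z)-alkylidene butenolide directly and returns to the route at 24.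

**Further compounds**

F1 | step 3 | racemic methyl (1S*,4aS*,8aS*)-2-[(tert-butyldimethylsilyl)oxy]-8a-methyl-5-oxo-1,4,4a,5,6,7,8,8a-octahydronaphthalene-1-carboxylate (both enantiomers written) | COC(=O)[C@@H]1C(O[Si](C)(C)C(C)(C)C)=CC[C@@H]2C(=O)CCC[C@]12C.COC(=O)[C@H]1C(O[Si](C)(C)C(C)(C)C)=CC[C@H]2C(=O)CCC[C@@]12C
F2 | step 3 | racemic methyl (1S*,4aS*,8aS*)-8a-methyl-2,5-dioxodecahydronaphthalene-1-carboxylate (both enantiomers written) | COC(=O)[C@@H]1C(=O)CC[C@@H]2C(=O)CCC[C@]12C.COC(=O)[C@H]1C(=O)CC[C@H]2C(=O)CCC[C@@]12C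
F3 | step 3 | racemic methyl (4aS*,8aS*)-8a-methyl-5-oxo-2-{[(trifluoromethyl)sulfonyl]oxy}-3,4,4a,5,6,7,8,8a-octahydronaphthalene-1-carboxylate (both enantiomers written) | COC(=O)C1=C(OS(=O)(=O)C(F)(F)F)CC[C@@H]2C(=O)CCC[C@]12C.COC(=O)C1=C(OS(=O)(=O)C(F)(F)F)CC[C@H]2C(=O)CCC[C@@]12C
F4 | step 3 | racemic cis-fused methyl (4aS*,8aS*)-2,8a-dimethyl-5-oxo-3,4,4a,5,6,7,8,8a-octahydronaphthalene-1-carboxylate (both enantiomers written) | COC(=O)C1=C(C)CC[C@@H]2C(=O)CCC[C@]12C.COC(=O)C1=C(C)CC[C@H]2C(=O)CCC[C@@]12C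
F5 | step 3 | racemic trans-fused methyl (4aR*,8aS*)-2,8a-dimethyl-5-oxo-3,4,4a,5,6,7,8,8a-octahydronaphthalene-1-carboxylate (both enantiomers written) | COC(=O)C1=C(C)CC[C@H]2C(=O)CCC[C@]12C.COC(=O)C1=C(C)CC[C@@H]2C(=O)CCC[C@@]12C
F6 | step 6 | methyl (4aS,8aS)-2,8a-dimethyl-5-methylidene-3,4,4a,5,6,7,8,8a-octahydronaphthalene-1-carboxylate | COC(=O)C1=C(C)CC[C@H]2C(=C)CCC[C@]12C
F7 | step 6 | methyl (4a'S,8a'S)-4a',6'-dimethyl-3',4',4a',7',8',8a'-hexahydro-2'H-spiro[cyclopropane-1,1'-naphthalene]-5'-carboxylate | COC(=O)C1=C(C)CC[C@H]2C3(CC3)CCC[C@]12C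
F8 | step 14 | tert-butyl(dimethyl){[(2E)-2-{2-[(4aS,8aS)-2,5,5,8a-tetramethyl-3,4,4a,5,6,7,8,8a-octahydronaphthalen-1-yl]ethyl}pent-2-en-4-yn-1-yl]oxy}silane | C#C/C=C(/CO[Si](C)(C)C(C)(C)C)CCC1=C(C)CC[C@H]2C(C)(C)CCC[C@]12C
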